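**Retrosynthetic overview**
1. The C2–aryl bond and the only stereocentre (2S) are made last, by enantioselective conjugate arylation of 7-hydroxy-6,8-diprenylchromone with 3,4-dimethoxyphenylboronic acid.
2. The chromone bicycle comes from two acyclic pieces in one flask: a doubly prenylated 1-methoxy-1,3-bis(silyloxy)diene and a terminal ynone carrying a masked aldehyde.
3. A [4+2] cycloaddition/aromatisation builds benzene ring A with every substituent in place, and acid then closes pyranone ring C in the same operation; ring B is bought.
4. The diene comes from methyl acetoacetate and two equivalents of prenyl bromide (γ- then α-alkylation, then bis-silylation); the ynone comes from ethyl 3,3-diethoxypropanoate by a Weinreb/ethynyl Grignard sequence.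

Assumption: Pd(OCOCF3)2 with a t-BuPyOx ligand is taken to arylate chromones with the same facial sense as 3-methylcyclohexenone ((S)-ligand gives the R product), so the (R)-ligand is used for the 2S target.

**Step 1**
Reactants: 1 methyl acetoacetate; 2 1-bromo-3-methylbut-2-ene (prenyl bromide, first equivalent)
Product: 4 methyl 7-methyl-2-(3-methylbut-2-en-1-yl)-3-oxooct-6-enoate (racemic), via mono-prenylated keto ester enolate 3 (not isolated)
Conditions: NaH (1.1 equiv), THF, 0 °C; n-BuLi (1.05 equiv), 0 °C; 2 (1.0 equiv), 0 °C, 30 min; then a second portion of 2 (1.1 equiv), 0 → 45 °C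
Reagents that add atoms: 1-bromo-3-methylbut-2-ene (second equivalent of 2), CC(C)=CCBr
Why: Weiler dianion alkylation puts the first prenyl group on the terminal (γ) carbon, and the remaining stabilised enolate of 3 is then C-alkylated (SN2, soft allylic bromide) at the central carbon on warming with the second equivalent; the stereocentre of 4 is flattened in step 2.

**Step 2**
Reactants: 4 methyl 7-methyl-2-(3-methylbut-2-en-1-yl)-3-oxooct-6-enoate
Product: 5 (3Z)-1-methoxy-7-methyl-2-(3-methylbut-2-en-1-yl)-1,3-bis(trimethylsilyloxy)octa-1,3,6-triene (crude, moisture-sensitive, used directly)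
Conditions: TMSOTf (2.3 equiv), Et3N (2.6 equiv), Et2O, 0 °C → rt; pentane extraction
Reagents that add atoms: trimethylsilyl trifluoromethanesulfonate, C[Si](C)(C)OS(=O)(=O)C(F)(F)F
Why: Soft enolisation–silylation (Simchen conditions) O-silylates the ketone enol and then the ester after γ-deprotonation to give the Chan-type 1,3-bis(silyloxy)diene, with the thermodynamically preferred 3Z enol ether that keeps the side chain outside the s-cis diene.

**Step 3**
Reactants: 6 ethyl 3,3-diethoxypropanoate
Product: 8 5,5-diethoxypent-1-yn-3-one, via Weinreb amide 7 (not isolated)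
Conditions: MeNH(OMe)·HCl (1.55 equiv), i-PrMgCl (3.0 equiv), THF, −20 → −5 °C; then HC≡CMgBr (3 equiv), 0 °C → rt; cold aq. NaHSO4 quench
Reagents that add atoms: ethynylmagnesium bromide, C#C[Mg]Br; N,O-dimethylhydroxylamine hydrochloride, CNOC.Cl (its atoms stay only in 7)
Why: Weinreb ketone synthesis, in which the magnesium amide converts the ester into amide 7 and the chelated tetrahedral adduct with the alkynyl Grignard stops over-addition, while the cold acidic quench keeps the freed amine from adding to the ynone.

**Step 4**
Reactants: 5 (3Z)-1-methoxy-7-methyl-2-(3-methylbut-2-en-1-yl)-1,3-bis(trimethylsilyloxy)octa-1,3,6-triene (1.3 equiv); 8 5,5-diethoxypent-1-yn-3-one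
Product: 11 7-hydroxy-6,8-bis(3-methylbut-2-en-1-yl)-4H-chromen-4-one, via cyclohexadiene cycloadduct 9 (not isolated), via aryl keto acetal 10 (not isolated)
Conditions: PhMe, 85 °C, 16 h, argon; then THF, 2 M aq. HCl, rt → 40 °C
Reagents that add atoms: none
Why: Proposed new method: the electron-rich ketene-acetal diene 5 should add to terminal ynone 8 with the usual regiochemistry of 1-alkoxy-1,3-bis(silyloxy)dienes (nucleophilic C4 to the alkyne terminus, ketene-acetal carbon to the acyl-bearing carbon), cycloadduct 9 aromatises by loss of methanol (on acid treatment through collapse of the desilylated hemiketal to a dienone that tautomerises) to give ring A with both prenyl groups, both oxygens and the acyl group in their final positions, and the aqueous acid also removes the silyl groups and lets the ortho-phenol of 10 attack the unmasked aldehyde carbon and lose ethanol to close pyranone ring C; the closest known reactions are the Diels–Alder benzannulation of Chan/Brassard-type dienes with alkynones or propiolates and the acid-mediated chromone closure of 2-hydroxyaryl β-keto acetals; no stereocentre survives.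

**Step 5**
Reactants: 11 7-hydroxy-6,8-bis(3-methylbut-2-en-1-yl)-4H-chromen-4-one; 12 (3,4-dimethoxyphenyl)boronic acid (2.5 equiv)
Product: 13 (2S)-2-(3,4-dimethoxyphenyl)-7-hydroxy-6,8-bis(3-methylbut-2-en-1-yl)-2,3-dihydro-4H-chromen-4-one (IN0946)
Conditions: Pd(OCOCF3)2 (8 mol %), (R)-t-BuPyOx [(R)-4-tert-butyl-2-(pyridin-2-yl)-4,5-dihydro-1,3-oxazole] (10 mol %), NH4PF6 (30 mol %), H2O (5 equiv), ClCH2CH2Cl, 60 °C, argon
Reagents that add atoms: none
Why: Enantioselective conjugate addition of an arylboronic acid to a chromone under cationic divalent palladium/pyridine–oxazoline catalysis, in which transmetalation gives an aryl–palladium species, ligand-controlled face-selective insertion of the C2=C3 bond places the aryl group at C2 (2S with the (R)-ligand), and water protonates the palladium enolate, so no base is present to open or racemise the flavanone.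

**Compound list**
1 | methyl acetoacetate | COC(=O)CC(C)=O | starting material
2 | 1-bromo-3-methylbut-2-ene (prenyl bromide) | CC(C)=CCBr | starting material
3 | methyl 7-methyl-3-oxooct-6-enoate (present as its enolate, not isolated) | COC(=O)CC(=O)CCC=C(C)C | intermediate
4 | methyl 7-methyl-2-(3-methylbut-2-en-1-yl)-3-oxooct-6-enoate (racemic) | COC(=O)C(CC=C(C)C)C(=O)CCC=C(C)C | intermediate
5 | (3Z)-1-methoxy-7-methyl-2-(3-methylbut-2-en-1-yl)-1,3-bis(trimethylsilyloxy)octa-1,3,6-triene (C1=C2 geometry undefined) | COC(O[Si](C)(C)C)=C(CC=C(C)C)/C(O[Si](C)(C)C)=C/CC=C(C)C | intermediate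
6 | ethyl 3,3-diethoxypropanoate | CCOC(=O)CC(OCC)OCC | starting material
7 | 3,3-diethoxy-N-methoxy-N-methylpropanamide (not isolated) | CCOC(CC(=O)N(C)OC)OCC | intermediate
8 | 5,5-diethoxypent-1-yn-3-one | CCOC(CC(=O)C#C)OCC | intermediate
9 | 3,3-diethoxy-1-[6-methoxy-3,5-bis(3-methylbut-2-en-1-yl)-4,6-bis(trimethylsilyloxy)cyclohexa-1,4-dien-1-yl]propan-1-one (stereoisomer mixture, not isolated) | CCOC(CC(=O)C1=CC(CC=C(C)C)C(O[Si](C)(C)C)=C(CC=C(C)C)C1(OC)O[Si](C)(C)C)OCC | intermediate
10 | 3,3-diethoxy-1-[2,4-dihydroxy-3,5-bis(3-methylbut-2-en-1-yl)phenyl]propan-1-one (not isolated) | CCOC(CC(=O)c1cc(CC=C(C)C)c(O)c(CC=C(C)C)c1O)OCC | intermediate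
11 | 7-hydroxy-6,8-bis(3-methylbut-2-en-1-yl)-4H-chromen-4-one | O=c1ccoc2c(CC=C(C)C)c(O)c(CC=C(C)C)cc12 | intermediate
12 | (3,4-dimethoxyphenyl)boronic acid | COc1ccc(B(O)O)cc1OC | starting material
13 | (2S)-2-(3,4-dimethoxyphenyl)-7-hydroxy-6,8-bis(3-methylbut-2-en-1-yl)-2,3-dihydro-4H-chromen-4-one | COc1ccc([C@@H]2CC(=O)c3cc(CC=C(C)C)c(O)c(CC=C(C)C)c3O2)cc1OC | target

**Totals**
Total step count: 5. Longest linear sequence: 4 steps (1 → 2 → 4 → 5); step 3 is the convergent branch.

**Steps most likely to fail, with fallbacks**

Step 4 is the riskiest. The diene is tetrasubstituted and hindered. The cycloadduct could lose silanol instead of methanol, which would leave an unreactive methyl ether at C8a. The acid stage could also cyclise a prenyl group onto a free phenol. The fallback sets out from 2 and comes back at 11, and gives up the de novo construction of ring A. Commercial 2',4'-dihydroxyacetophenone is C-prenylated twice with 2 in aqueous KOH to give 1-[2,4-dihydroxy-3,5-bis(3-methylbut-2-en-1-yl)phenyl]ethan-1-one F1, in modest yield after separation from mono- and O-prenylated material. Heating with N,N-dimethylformamide dimethyl acetal gives (2E)-3-(dimethylamino)-1-[2,4-dihydroxy-3,5-bis(3-methylbut-2-en-1-yl)phenyl]prop-2-en-1-one F2. Dilute HCl at room temperature then closes ring C with loss of dimethylamine to give 11.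

Step 5 is the next risk. The free phenol flanked by two prenyl groups may undergo oxidative cyclisation with cationic divalent palladium and kill the catalyst. The electron-rich boronic acid may protodeboronate. The facial sense rests on the stated assumption. The fallback sets out from 11 and comes back at 13, and changes both the protecting-group strategy and the metal. Compound 11 is silylated (TBSOTf, 2,6-lutidine, CH2Cl2) to 7-[(tert-butyldimethylsilyl)oxy]-6,8-bis(3-methylbut-2-en-1-yl)-4H-chromen-4-one F3. A monovalent rhodium catalyst made from [Rh(OH)(C8H12)]2 and an (S)-configured biaryl bisphosphine such as (S)-BINAP transfers the aryl group of 12 in a 1,4-addition (dioxane/H2O, 40 °C), using the facial model known for cyclic enones. This gives (2S)-7-[(tert-butyldimethylsilyl)oxy]-2-(3,4-dimethoxyphenyl)-6,8-bis(3-methylbut-2-en-1-yl)-2,3-dihydro-4H-chromen-4-one F4. Et3N·3HF in THF then removes the silyl group without base to give 13.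

Step 3 is the third risk. The liberated N,O-dimethylhydroxylamine can add to the terminal ynone, and the β-keto acetal can lose ethanol or polymerise on concentration. The fallback sets out from 6 and comes back at 8, and replaces acyl substitution by aldehyde addition and oxidation. Compound 6 is reduced with i-Bu2AlH (CH2Cl2, −78 °C) to 3,3-diethoxypropanal F5. Ethynylmagnesium bromide (THF, 0 °C) adds to give racemic 5,5-diethoxypent-1-yn-3-ol F6. Oxidation with MnO2 (CH2Cl2, rt) gives 8 under neutral conditions with no amine present.

**Further compounds**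
F1 | step 4 | 1-[2,4-dihydroxy-3,5-bis(3-methylbut-2-en-1-yl)phenyl]ethan-1-one | CC(=O)c1cc(CC=C(C)C)c(O)c(CC=C(C)C)c1O
F2 | step 4 | (2E)-3-(dimethylamino)-1-[2,4-dihydroxy-3,5-bis(3-methylbut-2-en-1-yl)phenyl]prop-2-en-1-one | CN(C)/C=C/C(=O)c1cc(CC=C(C)C)c(O)c(CC=C(C)C)c1O
F3 | step 5 | 7-[(tert-butyldimethylsilyl)oxy]-6,8-bis(3-methylbut-2-en-1-yl)-4H-chromen-4-one | O=c1ccoc2c(CC=C(C)C)c(O[Si](C)(C)C(C)(C)C)c(CC=C(C)C)cc12
F4 | step 5 | (2S)-7-[(tert-butyldimethylsilyl)oxy]-2-(3,4-dimethoxyphenyl)-6,8-bis(3-methylbut-2-en-1-yl)-2,3-dihydro-4H-chromen-4-one | COc1ccc([C@@H]2CC(=O)c3cc(CC=C(C)C)c(O[Si](C)(C)C(C)(C)C)c(CC=C(C)C)c3O2)cc1OC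
F5 | step 3 | 3,3-diethoxypropanal | CCOC(CC=O)OCC
F6 | step 3 | 5,5-diethoxypent-1-yn-3-ol (racemic) | CCOC(CC(O)C#C)OCC
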